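**Retrosynthetic overview**
1. Final operations: remove three phenolic MOM groups, and before that cut the allylic ester C–O bond (Steglich) into a ferulic acid unit and a chalcone bearing the (Z)-allylic alcohol.
2. Cut the chalcone Cα=Cβ bond (Claisen–Schmidt) into a 3-substituted resacetophenone and 4-hydroxybenzaldehyde.
3. Key cut, ArCH2–CH= bond: a new metal-free deaminative borono-alkenylation joins the C3 Mannich base of 2,4-dihydroxyacetophenone to a Z-locked cyclic alkenylboronic hemiester through a boron-bound o-quinone methide.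
4. The Z geometry is set by anti-carbomagnesiation of propargyl alcohol, locked in a five-membered oxaborole, and transferred with retention.
5. Rings: no ring of the target is built. All three benzene rings are bought, and the only rings made are transient boron or magnesium heterocycles.

Assumption: the target has no stereocentre and is achiral, so "single enantiomer" is read as the single geometric isomer (E-cinnamate, Z-trisubstituted alkene, E-enone) written in the SMILES.

**Step 1**
Reactants: 1 prop-2-yn-1-ol
Product: 4 4-methyl-1,2-oxaborol-2(5H)-ol, via cyclic (Z)-alkenylmagnesium alkoxide chelate 2 (not isolated), via 2-methoxy-4-methyl-2,5-dihydro-1,2-oxaborole 3 (not isolated)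
Conditions: MeMgBr (3 equiv), CuI (10 mol %), THF, −10 °C → rt; cannulate into B(OMe)3 (4 equiv), THF, −78 °C → rt; 1 M HCl, NaCl-saturated extraction
Reagents that add atoms: methylmagnesium bromide C[Mg]Br; trimethyl borate COB(OC)OC; water O
Why: Cu-catalysed anti-carbomagnesiation of the propargylic alkoxide puts CH3 on C2 and Mg on C3 cis to CH2O (chelate 2), and the standard Grignard/borate quench with hydrolysis closes the five-membered oxaborole, which locks the Z geometry.

**Step 2**
Reactants: 5 2,4-dihydroxyacetophenone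
Product: 6 1-{3-[(dimethylamino)methyl]-2,4-dihydroxyphenyl}ethan-1-one
Conditions: CH2(NMe2)2 (1.1 equiv), 1,4-dioxane, 90 °C
Reagents that add atoms: bis(dimethylamino)methane CN(C)CN(C)C
Why: In this phenol Mannich aminomethylation, C3 lies between the two OH groups and is the most nucleophilic ring carbon, and the neutral aminal leaves the methyl ketone untouched.

**Step 3**
Reactants: 6 1-{3-[(dimethylamino)methyl]-2,4-dihydroxyphenyl}ethan-1-one; 4 4-methyl-1,2-oxaborol-2(5H)-ol
Product: 10 1-{2,4-dihydroxy-3-[(2Z)-4-hydroxy-3-methylbut-2-en-1-yl]phenyl}ethan-1-one, via spiro N→B aryloxyborate chelate 7 (not isolated), via boron-bound o-quinone methide 8 (not isolated), via nine-membered cyclic (Z)-aminoborate 9 (not isolated)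
Conditions: 4 (1.5 equiv), 4 Å MS, PhMe, 110 °C; then H2O, rt
Reagents that add atoms: none
Why: Proposed new method: metal-free deaminative borono-alkenylation of a phenolic Mannich base, in which the free 4-OH of 6 condenses with the B–OH of 4 and the benzylic NMe2 binds boron (7), making the amine an ammonium-type leaving group and the phenol oxygen an electron-rich borate oxygen, so C–N heterolysis gives the o-quinone methide still held on tetracoordinate boron (8), whose B-bound sp2 carbon migrates to the exocyclic CH2 through a six-membered transition state driven by re-aromatisation and with retention of alkene geometry (the CH2O arm stays on boron, so only Z-configured 9 can form), reversible O/N additions to the quinone methide drain into this irreversible C–C bond formation, and water then releases 10; the closest known reaction types are the Petasis borono-Mannich reaction and the diol-catalysed 1,4-addition of alkenylboronates to aryl-stabilised o-quinone methides, neither shown for a parent CH2 quinone methide released from a Mannich base nor for a cyclic Z-alkenylboronic hemiester.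

**Step 4**
Reactants: 10 1-{2,4-dihydroxy-3-[(2Z)-4-hydroxy-3-methylbut-2-en-1-yl]phenyl}ethan-1-one
Product: 11 1-{2-hydroxy-3-[(2Z)-4-hydroxy-3-methylbut-2-en-1-yl]-4-(methoxymethoxy)phenyl}ethan-1-one
Conditions: MOMCl (1.05 equiv), K2CO3, acetone, 0 °C → rt
Reagents that add atoms: chloromethyl methyl ether COCCl
Why: In this Williamson-type O-alkylation K2CO3 ionises only the acidic free 4-OH, because the 2-OH is tied up in the hydrogen bond to the ketone and the allylic alcohol is not deprotonated.

**Step 5**
Reactants: 12 4-hydroxybenzaldehyde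
Product: 13 4-(methoxymethoxy)benzaldehyde
Conditions: MOMCl, K2CO3, acetone, 0 °C → rt
Reagents that add atoms: chloromethyl methyl ether COCCl
Why: This is a Williamson-type O-alkylation of an acidic para-formyl phenoxide, and the aldehyde is inert to it.

**Step 6**
Reactants: 11 1-{2-hydroxy-3-[(2Z)-4-hydroxy-3-methylbut-2-en-1-yl]-4-(methoxymethoxy)phenyl}ethan-1-one; 13 4-(methoxymethoxy)benzaldehyde
Product: 15 (2E)-1-{2-hydroxy-3-[(2Z)-4-hydroxy-3-methylbut-2-en-1-yl]-4-(methoxymethoxy)phenyl}-3-[4-(methoxymethoxy)phenyl]prop-2-en-1-one, via racemic β-hydroxy ketone (aldol adduct) 14 (not isolated)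
Conditions: 50 % aq KOH, EtOH, rt, 48 h; then 1 M HCl to pH 5–6, 0 °C
Reagents that add atoms: none
Why: In this Claisen–Schmidt condensation E1cB loss of water from 14 gives the conjugated E-enone under thermodynamic control, while the MOM ethers, the free allylic alcohol and the isolated Z-alkene are inert to KOH at rt.

**Step 7**
Reactants: 16 (E)-ferulic acid
Product: 17 methoxymethyl (2E)-3-[3-methoxy-4-(methoxymethoxy)phenyl]prop-2-enoate
Conditions: MOMCl (2.3 equiv), K2CO3, DMF, 0 °C → rt
Reagents that add atoms: chloromethyl methyl ether COCCl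
Why: Carboxylate and phenoxide are both O-alkylated (Williamson type), and the E-alkene bought with the acid is not touched.

**Step 8**
Reactants: 17 methoxymethyl (2E)-3-[3-methoxy-4-(methoxymethoxy)phenyl]prop-2-enoate
Product: 18 (2E)-3-[3-methoxy-4-(methoxymethoxy)phenyl]prop-2-enoic acid
Conditions: LiOH, THF/H2O, rt; then 1 M HCl to pH 4, 0 °C
Reagents that add atoms: lithium hydroxide [Li+].[OH-]
Why: Saponification (acyl substitution) cleaves only the ester, because the aryl MOM acetal is base-stable and survives the brief cold pH 4 work-up.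

**Step 9**
Reactants: 15 (2E)-1-{2-hydroxy-3-[(2Z)-4-hydroxy-3-methylbut-2-en-1-yl]-4-(methoxymethoxy)phenyl}-3-[4-(methoxymethoxy)phenyl]prop-2-en-1-one; 18 (2E)-3-[3-methoxy-4-(methoxymethoxy)phenyl]prop-2-enoic acid
Product: 20 tri-O-MOM gemichalcone A, (2Z)-4-{2-hydroxy-6-(methoxymethoxy)-3-[(2E)-3-[4-(methoxymethoxy)phenyl]prop-2-enoyl]phenyl}-2-methylbut-2-en-1-yl (2E)-3-[3-methoxy-4-(methoxymethoxy)phenyl]prop-2-enoate, via O-acylisourea of 18 19 (not isolated)
Conditions: 18 (1.05 equiv), DIC, DMAP (10 mol %), CH2Cl2, 0 °C → rt, dark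
Reagents that add atoms: none
Why: In this Steglich esterification the primary allylic alcohol is acylated far faster than the ketone-chelated 2'-OH, and because the allylic C–O bond is never broken the Z geometry is kept.

**Step 10**
Reactants: 20 tri-O-MOM gemichalcone A
Product: 21 gemichalcone A
Conditions: 3 M aq HCl/THF/i-PrOH (1:2:2), 40 °C, dark
Reagents that add atoms: none
Why: Acid-catalysed acetal hydrolysis frees the three phenols, while the allylic ester could ionise only to an allyl cation whose methyl sits on the nodal central carbon (no tertiary stabilisation), so the ester, the Z-alkene and both E-enoates survive these mild, methanol-free conditions.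

**Compound list**
1 | prop-2-yn-1-ol | C#CCO | starting material
2 | cyclic (Z)-alkenylmagnesium alkoxide chelate (4-methyl-1-oxa-2-magnesacyclopent-3-ene) | CC1=C[Mg]OC1 | intermediate (not isolated)
3 | 2-methoxy-4-methyl-2,5-dihydro-1,2-oxaborole | COB1OCC(C)=C1 | intermediate (not isolated)
4 | 4-methyl-1,2-oxaborol-2(5H)-ol | CC1=CB(O)OC1 | intermediate
5 | 2,4-dihydroxyacetophenone | CC(=O)c1ccc(O)cc1O | starting material
6 | 1-{3-[(dimethylamino)methyl]-2,4-dihydroxyphenyl}ethan-1-one | CC(=O)c1ccc(O)c(CN(C)C)c1O | intermediate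
7 | spiro N→B aryloxyborate chelate (4-O–B bond, benzylic NMe2 datively bound to the oxaborole boron) | CC(=O)c1ccc2c(c1O)C[N+](C)(C)[B-]1(O2)OCC(C)=C1 | intermediate (not isolated)
8 | o-quinone methide (3-methylene, C4=O) bound through oxygen to 2-(dimethylamino)-4-methyloxaborole | C=C1C(=[O+][B-]2(N(C)C)OCC(C)=C2)C=CC(C(C)=O)=C1O | intermediate (not isolated)
9 | nine-membered cyclic (Z)-aminoborate, ArO–B(NMe2)–OCH2C(CH3)=CHCH2–Ar | CC(=O)c1ccc2OB(N(C)C)OC/C(C)=C\Cc2c1O | intermediate (not isolated)
10 | 1-{2,4-dihydroxy-3-[(2Z)-4-hydroxy-3-methylbut-2-en-1-yl]phenyl}ethan-1-one | CC(=O)c1ccc(O)c(C/C=C(/C)CO)c1O | intermediate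
11 | 1-{2-hydroxy-3-[(2Z)-4-hydroxy-3-methylbut-2-en-1-yl]-4-(methoxymethoxy)phenyl}ethan-1-one | CC(=O)c1ccc(OCOC)c(C/C=C(/C)CO)c1O | intermediate
12 | 4-hydroxybenzaldehyde | O=Cc1ccc(O)cc1 | starting material
13 | 4-(methoxymethoxy)benzaldehyde | COCOc1ccc(C=O)cc1 | intermediate
14 | racemic 3-hydroxy-1-{2-hydroxy-3-[(2Z)-4-hydroxy-3-methylbut-2-en-1-yl]-4-(methoxymethoxy)phenyl}-3-[4-(methoxymethoxy)phenyl]propan-1-one | COCOc1ccc(C(O)CC(=O)c2ccc(OCOC)c(C/C=C(/C)CO)c2O)cc1 | intermediate (not isolated)
15 | (2E)-1-{2-hydroxy-3-[(2Z)-4-hydroxy-3-methylbut-2-en-1-yl]-4-(methoxymethoxy)phenyl}-3-[4-(methoxymethoxy)phenyl]prop-2-en-1-one | COCOc1ccc(/C=C/C(=O)c2ccc(OCOC)c(C/C=C(/C)CO)c2O)cc1 | intermediate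
16 | (E)-ferulic acid | COc1cc(/C=C/C(=O)O)ccc1O | starting material
17 | methoxymethyl (2E)-3-[3-methoxy-4-(methoxymethoxy)phenyl]prop-2-enoate | COCOC(=O)/C=C/c1ccc(OCOC)c(OC)c1 | intermediate
18 | (2E)-3-[3-methoxy-4-(methoxymethoxy)phenyl]prop-2-enoic acid | COCOc1ccc(/C=C/C(=O)O)cc1OC | intermediate
19 | O-acylisourea from 18 and diisopropylcarbodiimide | COCOc1ccc(/C=C/C(=O)OC(=NC(C)C)NC(C)C)cc1OC | intermediate (not isolated)
20 | tri-O-MOM gemichalcone A | COCOc1ccc(/C=C/C(=O)OC/C(C)=C\Cc2c(OCOC)ccc(C(=O)/C=C/c3ccc(OCOC)cc3)c2O)cc1OC | intermediate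
21 | gemichalcone A | COc1cc(/C=C/C(=O)OC/C(C)=C\Cc2c(O)ccc(C(=O)/C=C/c3ccc(O)cc3)c2O)ccc1O | target

**Totals**
Total step count: 10.
Longest linear sequence: 6 steps (1 → 4 → 10 → 11 → 15 → 20 → 21, which is the same length as the line starting from 5).

**Three steps most likely to fail**

Step 3 (the proposed new step) is the highest risk.
- C–N cleavage may need a much higher temperature than 110 °C.
- The parent quinone methide may oligomerise.
- Boron may rest unproductively in the 2-O/ketone chelate.

The fallback uses only known chemistry. It sets out from 6 (and uses 4) and comes back at 10. Boiling 6 in acetic anhydride is the classical exchange of a phenolic Mannich base and gives [3-acetyl-2,6-bis(acetyloxy)phenyl]methyl acetate F1. HBr in AcOH at rt turns the benzylic acetate into 4-acetyl-2-(bromomethyl)benzene-1,3-diyl diacetate F2. A Pd-catalysed, stereoretentive Suzuki–Miyaura benzyl–alkenyl coupling of F2 with 4 (PdCl2(dppf), CsF, THF, 60 °C) gives 4-acetyl-2-[(2Z)-4-hydroxy-3-methylbut-2-en-1-yl]benzene-1,3-diyl diacetate F3. Catalytic K2CO3 in MeOH then removes both phenolic acetates to give 10.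

Step 1 is the second risk.
- The small, polar oxaborole may be lost on extraction.
- Excess MeMgBr may add a second carbon to boron and give a borinic acid.

The fallback sets out from 1 and comes back at 4. The same carbomagnesiation (through 2) is quenched with I2, and the robust, storable (2Z)-3-iodo-2-methylprop-2-en-1-ol F4 is isolated. A Miyaura borylation (B2pin2, PdCl2(dppf), KOAc, dioxane, 80 °C) replaces the Grignard/borate C–B bond formation and gives (2Z)-2-methyl-3-(4,4,5,5-tetramethyl-1,3,2-dioxaborolan-2-yl)prop-2-en-1-ol F5. Stirring F5 with dilute aqueous acid lets the cis hydroxyl displace pinacol and closes it to 4.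

Step 10 is the third risk.
- Acid may solvolyse the cinnamate.
- Acid may close a chroman onto the side chain.
- Acid may isomerise the 2'-hydroxychalcone to the flavanone.

The fallback sets out from 15 and comes back at 21. It avoids any deprotection after the ester is in place. The two MOM groups of 15 are removed first (HCl, MeOH, rt) to give (2E)-1-{2,4-dihydroxy-3-[(2Z)-4-hydroxy-3-methylbut-2-en-1-yl]phenyl}-3-(4-hydroxyphenyl)prop-2-en-1-one F6. F6 is then joined directly to unprotected ferulic acid 16 by a chemoselective Mitsunobu esterification (PPh3, DIAD, THF, 0 °C). In that reaction only the aliphatic alcohol is activated and only the carboxylic acid is acidic enough to act as the nucleophile, so 21 is obtained directly.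

**Further compounds**
F1 | step 3 | [3-acetyl-2,6-bis(acetyloxy)phenyl]methyl acetate | CC(=O)OCc1c(OC(C)=O)ccc(C(C)=O)c1OC(C)=O
F2 | step 3 | 4-acetyl-2-(bromomethyl)benzene-1,3-diyl diacetate | CC(=O)Oc1ccc(C(C)=O)c(OC(C)=O)c1CBr
F3 | step 3 | 4-acetyl-2-[(2Z)-4-hydroxy-3-methylbut-2-en-1-yl]benzene-1,3-diyl diacetate | CC(=O)Oc1ccc(C(C)=O)c(OC(C)=O)c1C/C=C(/C)CO
F4 | step 1 | (2Z)-3-iodo-2-methylprop-2-en-1-ol | OC/C(C)=C\I
F5 | step 1 | (2Z)-2-methyl-3-(4,4,5,5-tetramethyl-1,3,2-dioxaborolan-2-yl)prop-2-en-1-ol | OC/C(C)=C\B1OC(C)(C)C(C)(C)O1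
F6 | step 10 | (2E)-1-{2,4-dihydroxy-3-[(2Z)-4-hydroxy-3-methylbut-2-en-1-yl]phenyl}-3-(4-hydroxyphenyl)prop-2-en-1-one | O=C(/C=C/c1ccc(O)cc1)c1ccc(O)c(C/C=C(/C)CO)c1O
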